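Ring C of the flavanone is disconnected at C3–C4. The feature exploited is the C4 ketone of ring C flanked by the C3 methylene and the O1–C2 benzylic ether: a ketone is a hydrolysed enol ether, so ring C can be closed as a 4-silyloxy-2H-chromene by ring-closing olefin metathesis, which joins C3 to C4 with loss of ethylene. The precursor is an aryl 1-arylallyl ether: O1 of ring A already carries C2 (S, set by iridium-catalysed asymmetric allylic etherification of a ring B cinnamyl carbonate) and the acetyl group of ring A is masked as its silyl enol ether. One buffered fluoride step then frees the ketone and all hydroxyl groups.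

Key step: step 11

Remarks on the chemistry:
- The single stereocentre of the target (C2) is S, the configuration of the natural flavanones.
- TIPS = triisopropylsilyl, TES = triethylsilyl.
- Compounds 1, 3 and 10 are taken as commercial.
- The phosphoramidite enantiomer in step 9 is the one expected to give the S ether. If the sense of induction proved opposite, the mirror-image ligand would be used.

Step 1
Reactants: 1 geranyl acetate
Product: 2 (2E)-7-hydroxy-3,7-dimethyloct-2-en-1-yl acetate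
Conditions: Co(acac)2 (10 mol%), PhSiH3 (2 equiv), O2 (1 atm), THF, rt
Reagents that add atoms: dioxygen, O=O
Why: Mukaiyama hydration (hydrogen atom transfer from a cobalt hydride, capture of the tertiary radical by O2, reduction of the peroxide) is Markovnikov and should prefer the electron-richer distal alkene over the one deactivated by the allylic acetate, leaving the E geometry at C2=C3 untouched.

Step 2
Reactants: 3 3-bromo-4,5-dihydroxybenzaldehyde
Product: 4 3-bromo-4,5-bis(triisopropylsilyloxy)benzaldehyde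
Conditions: TIPSOTf (2.4 equiv), 2,6-lutidine (3 equiv), CH2Cl2, 0 °C to rt
Reagents that add atoms: triisopropylsilyl triflate, CC(C)[Si](OS(=O)(=O)C(F)(F)F)(C(C)C)C(C)C
Why: O-silylation of both catechol hydroxyls with the reactive silyl triflate should give base-robust aryl TIPS ethers that survive the coupling steps and fall to fluoride at the end.

Step 3
Reactants: 4 3-bromo-4,5-bis(triisopropylsilyloxy)benzaldehyde
Product: 5 3-(4,4,5,5-tetramethyl-1,3,2-dioxaborolan-2-yl)-4,5-bis(triisopropylsilyloxy)benzaldehyde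
Conditions: B2pin2 (1.3 equiv), PdCl2(dppf) (5 mol%), KOAc (3 equiv), 1,4-dioxane, 90 °C
Reagents that add atoms: bis(pinacolato)diboron, CC1(C)OB(OC1(C)C)B1OC(C)(C)C(C)(C)O1
Why: Miyaura borylation of the aryl bromide tolerates the aldehyde and the silyl ethers and turns ring B into the nucleophilic partner for the allyl–aryl coupling.

Step 4
Reactants: 5 3-(4,4,5,5-tetramethyl-1,3,2-dioxaborolan-2-yl)-4,5-bis(triisopropylsilyloxy)benzaldehyde; 2 (2E)-7-hydroxy-3,7-dimethyloct-2-en-1-yl acetate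
Product: 6 3-[(2E)-7-hydroxy-3,7-dimethyloct-2-en-1-yl]-4,5-bis(triisopropylsilyloxy)benzaldehyde
Conditions: Pd2(dba)3 (2.5 mol%), PPh3 (10 mol%), K2CO3 (2 equiv), THF/H2O (10:1), 60 °C
Reagents that add atoms: none
Why: In this Suzuki–Miyaura allyl–aryl coupling the allylic acetate ionizes to a π-allylpalladium species (Tsuji–Trost type), the arylboronate transmetalates, and reductive elimination at the unhindered CH2 terminus should give the linear product with the E alkene retained.

Step 5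
Reactants: 6 3-[(2E)-7-hydroxy-3,7-dimethyloct-2-en-1-yl]-4,5-bis(triisopropylsilyloxy)benzaldehyde
Product: 7 ethyl (2E)-3-{3-[(2E)-7-hydroxy-3,7-dimethyloct-2-en-1-yl]-4,5-bis(triisopropylsilyloxy)phenyl}prop-2-enoate
Conditions: (EtO)2P(O)CH2CO2Et (1.3 equiv), LiCl, DBU, MeCN, rt
Reagents that add atoms: triethyl phosphonoacetate, CCOC(=O)CP(=O)(OCC)OCC
Why: Horner–Wadsworth–Emmons olefination under Masamune–Roush conditions is E-selective and mild enough for the free tertiary alcohol and the aryl silyl ethers; the phosphonate carbon becomes C3 of the target.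

Step 6
Reactants: 7 ethyl (2E)-3-{3-[(2E)-7-hydroxy-3,7-dimethyloct-2-en-1-yl]-4,5-bis(triisopropylsilyloxy)phenyl}prop-2-enoate
Product: 8 (2E)-8-{5-[(1E)-3-hydroxyprop-1-en-1-yl]-2,3-bis(triisopropylsilyloxy)phenyl}-2,6-dimethyloct-6-en-2-ol
Conditions: i-Bu2AlH (3.5 equiv), CH2Cl2, −78 °C; aq. potassium sodium tartrate (KNaC4H4O6)
Reagents that add atoms: none
Why: 1,2-reduction of the enoate by i-Bu2AlH at low temperature should give the cinnamyl alcohol without touching either alkene or the silyl ethers.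

Step 7
Reactants: 8 (2E)-8-{5-[(1E)-3-hydroxyprop-1-en-1-yl]-2,3-bis(triisopropylsilyloxy)phenyl}-2,6-dimethyloct-6-en-2-ol
Product: 9 methyl (2E)-3-{3-[(2E)-7-hydroxy-3,7-dimethyloct-2-en-1-yl]-4,5-bis(triisopropylsilyloxy)phenyl}prop-2-en-1-yl carbonate
Conditions: ClCO2Me (1.3 equiv), pyridine, CH2Cl2, 0 °C
Reagents that add atoms: methyl chloroformate, COC(=O)Cl
Why: Acylation with the chloroformate is selective for the primary allylic alcohol over the hindered tertiary alcohol and installs the leaving group for the iridium step.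

Step 8
Reactants: 10 2',4',6'-trihydroxyacetophenone
Product: 11 1-[2-hydroxy-4,6-bis(triisopropylsilyloxy)phenyl]ethanone
Conditions: TIPSCl (2.1 equiv), imidazole (4 equiv), DMF, 0 °C to rt
Reagents that add atoms: triisopropylsilyl chloride, CC(C)[Si](Cl)(C(C)C)C(C)C
Why: With two equivalents of silyl chloride the para hydroxyl and one ortho hydroxyl should be silylated, while the last ortho hydroxyl, locked in a hydrogen bond to the acetyl oxygen, stays free as the future O1.

Step 9
Reactants: 9 methyl (2E)-3-{3-[(2E)-7-hydroxy-3,7-dimethyloct-2-en-1-yl]-4,5-bis(triisopropylsilyloxy)phenyl}prop-2-en-1-yl carbonate; 11 1-[2-hydroxy-4,6-bis(triisopropylsilyloxy)phenyl]ethanone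
Product: 13 1-[2-({(1S)-1-[3-((2E)-7-hydroxy-3,7-dimethyloct-2-en-1-yl)-4,5-bis(triisopropylsilyloxy)phenyl]prop-2-en-1-yl}oxy)-4,6-bis(triisopropylsilyloxy)phenyl]ethanone, via lithium 2-acetyl-3,5-bis(triisopropylsilyloxy)phenoxide 12 (not isolated)
Conditions: 11 (1.5 equiv), LiN(SiMe3)2 (1.5 equiv), THF, 0 °C; then 9, [Ir(cod)Cl]2 (2 mol%), (Sa,Sc,Sc)-O,O'-(1,1'-binaphthalene-2,2'-diyl) N,N-bis(1-phenylethyl)phosphoramidite (4 mol%), THF, rt to 40 °C
Reagents that add atoms: none
Why: In this iridium-catalysed asymmetric allylic etherification the cyclometalated iridium–phosphoramidite complex ionizes the carbonate to an allyl complex that the phenoxide oxygen attacks at the aryl-bearing terminus, giving the branched ether; the chiral ligand selects the allyl face and so sets C2 as S.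

Step 10
Reactants: 13 1-[2-({(1S)-1-[3-((2E)-7-hydroxy-3,7-dimethyloct-2-en-1-yl)-4,5-bis(triisopropylsilyloxy)phenyl]prop-2-en-1-yl}oxy)-4,6-bis(triisopropylsilyloxy)phenyl]ethanone
Product: 14 the bis-TES derivative of 13: triethylsilyl enol ether of the acetyl group (1-(triethylsilyloxy)vinyl on ring A) and triethylsilyl ether of the tertiary alcohol, C2 still S
Conditions: TESOTf (3 equiv), Et3N (5 equiv), CH2Cl2, −78 to 0 °C
Reagents that add atoms: triethylsilyl triflate, CC[Si](CC)(CC)OS(=O)(=O)C(F)(F)F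
Why: Soft enolization of the methyl ketone (O-silylation, then deprotonation by Et3N) gives the 1-silyloxyvinyl group and the tertiary alcohol is silylated in the same operation, the excess amine keeping the medium non-acidic so that the ionizable allylic aryl ether and its stereocentre survive.

Step 11
Reactants: 14 the bis-TES derivative of 13
Product: 15 (2S)-2-{3-[(2E)-3,7-dimethyl-7-(triethylsilyloxy)oct-2-en-1-yl]-4,5-bis(triisopropylsilyloxy)phenyl}-4-(triethylsilyloxy)-5,7-bis(triisopropylsilyloxy)-2H-chromene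
Conditions: second-generation Hoveyda–Grubbs catalyst RuCl2(H2IMes)(=CH-C6H4-2-OiPr) (10 mol%), 1,4-benzoquinone (20 mol%), toluene (0.005 M), 70 °C, argon sparge
Reagents that add atoms: none
Why: The ruthenium alkylidene should initiate at the monosubstituted vinyl group to give a carbene at C3, which adds intramolecularly to the 1,1-disubstituted silyl enol ether ([2+2] cycloaddition, then cycloreversion), joining C3 to C4 as the enol ether double bond and expelling ethylene. The closest known reaction types are ring-closing metathesis of olefinic silyl enol ethers to cyclic silyl enol ethers and of 2-vinylphenyl 1-arylallyl ethers to 2-aryl-2H-chromenes. Ring C is closed as a six-membered ring by ring-closing olefin metathesis, both reacting carbons (C3 and C4) becoming ring members, with ring A holding the two alkenes in an ortho relationship that favours closure. No stereocentre is formed; C2 keeps the S configuration set in step 9 because no bond to it is made or broken and the neutral conditions stay well below the temperatures of aromatic Claisen rearrangement. The step needs chemoselectivity over the trisubstituted side-chain alkene, which is secured by geometry (closure onto it would need a meta-bridged ring) and by high dilution, which disfavours cross-metathesis of a trisubstituted alkene, while benzoquinone should suppress ruthenium hydride isomerization of the allyl ether. The C3=C4 enol ether formed here is the masked C4 ketone of ring C.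

Step 12
Reactants: 15 (2S)-2-{3-[(2E)-3,7-dimethyl-7-(triethylsilyloxy)oct-2-en-1-yl]-4,5-bis(triisopropylsilyloxy)phenyl}-4-(triethylsilyloxy)-5,7-bis(triisopropylsilyloxy)-2H-chromene
Product: 16 propolin B, (2S)-2-{3,4-dihydroxy-5-[(2E)-7-hydroxy-3,7-dimethyloct-2-en-1-yl]phenyl}-5,7-dihydroxy-2,3-dihydro-4H-chromen-4-one
Conditions: Bu4NF (8 equiv), AcOH (10 equiv), THF, 0 °C to rt
Reagents that add atoms: none
Why: Fluoride should cleave the four aryl TIPS ethers, the tertiary TES ether and the silyl enol ether, whose protonation at C3 gives the C4 ketone, while the acetic acid buffer keeps the medium from turning basic so that the flavanone does not ring-open by retro-oxa-Michael reaction and C2 stays S.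

Compound list
1 | geranyl acetate, (2E)-3,7-dimethylocta-2,6-dien-1-yl acetate | CC(=O)OC/C=C(\C)CCC=C(C)C | starting material
2 | (2E)-7-hydroxy-3,7-dimethyloct-2-en-1-yl acetate | CC(=O)OC/C=C(\C)CCCC(C)(C)O | intermediate
3 | 3-bromo-4,5-dihydroxybenzaldehyde | O=Cc1cc(O)c(O)c(Br)c1 | starting material
4 | 3-bromo-4,5-bis(triisopropylsilyloxy)benzaldehyde | O=Cc1cc(O[Si](C(C)C)(C(C)C)C(C)C)c(O[Si](C(C)C)(C(C)C)C(C)C)c(Br)c1 | intermediate
5 | 3-(4,4,5,5-tetramethyl-1,3,2-dioxaborolan-2-yl)-4,5-bis(triisopropylsilyloxy)benzaldehyde | O=Cc1cc(O[Si](C(C)C)(C(C)C)C(C)C)c(O[Si](C(C)C)(C(C)C)C(C)C)c(B2OC(C)(C)C(C)(C)O2)c1 | intermediate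
6 | 3-[(2E)-7-hydroxy-3,7-dimethyloct-2-en-1-yl]-4,5-bis(triisopropylsilyloxy)benzaldehyde | O=Cc1cc(O[Si](C(C)C)(C(C)C)C(C)C)c(O[Si](C(C)C)(C(C)C)C(C)C)c(C/C=C(\C)CCCC(C)(C)O)c1 | intermediate
7 | ethyl (2E)-3-{3-[(2E)-7-hydroxy-3,7-dimethyloct-2-en-1-yl]-4,5-bis(triisopropylsilyloxy)phenyl}prop-2-enoate | CCOC(=O)/C=C/c1cc(O[Si](C(C)C)(C(C)C)C(C)C)c(O[Si](C(C)C)(C(C)C)C(C)C)c(C/C=C(\C)CCCC(C)(C)O)c1 | intermediate
8 | (2E)-8-{5-[(1E)-3-hydroxyprop-1-en-1-yl]-2,3-bis(triisopropylsilyloxy)phenyl}-2,6-dimethyloct-6-en-2-ol (the ring B cinnamyl alcohol) | OC/C=C/c1cc(O[Si](C(C)C)(C(C)C)C(C)C)c(O[Si](C(C)C)(C(C)C)C(C)C)c(C/C=C(\C)CCCC(C)(C)O)c1 | intermediate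
9 | methyl (2E)-3-{3-[(2E)-7-hydroxy-3,7-dimethyloct-2-en-1-yl]-4,5-bis(triisopropylsilyloxy)phenyl}prop-2-en-1-yl carbonate | COC(=O)OC/C=C/c1cc(O[Si](C(C)C)(C(C)C)C(C)C)c(O[Si](C(C)C)(C(C)C)C(C)C)c(C/C=C(\C)CCCC(C)(C)O)c1 | intermediate
10 | 2',4',6'-trihydroxyacetophenone | CC(=O)c1c(O)cc(O)cc1O | starting material
11 | 1-[2-hydroxy-4,6-bis(triisopropylsilyloxy)phenyl]ethanone | CC(=O)c1c(O)cc(O[Si](C(C)C)(C(C)C)C(C)C)cc1O[Si](C(C)C)(C(C)C)C(C)C | intermediate
12 | lithium 2-acetyl-3,5-bis(triisopropylsilyloxy)phenoxide (not isolated) | CC(=O)c1c([O-])cc(O[Si](C(C)C)(C(C)C)C(C)C)cc1O[Si](C(C)C)(C(C)C)C(C)C.[Li+] | intermediate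
13 | 1-[2-({(1S)-1-[3-((2E)-7-hydroxy-3,7-dimethyloct-2-en-1-yl)-4,5-bis(triisopropylsilyloxy)phenyl]prop-2-en-1-yl}oxy)-4,6-bis(triisopropylsilyloxy)phenyl]ethanone | CC(=O)c1c(O[C@@H](C=C)c2cc(O[Si](C(C)C)(C(C)C)C(C)C)c(O[Si](C(C)C)(C(C)C)C(C)C)c(C/C=C(\C)CCCC(C)(C)O)c2)cc(O[Si](C(C)C)(C(C)C)C(C)C)cc1O[Si](C(C)C)(C(C)C)C(C)C | intermediate
14 | bis-TES derivative of 13 (S): ring A carries 1-(triethylsilyloxy)vinyl, the side-chain tertiary alcohol is a TES ether | C=C(O[Si](CC)(CC)CC)c1c(O[C@@H](C=C)c2cc(O[Si](C(C)C)(C(C)C)C(C)C)c(O[Si](C(C)C)(C(C)C)C(C)C)c(C/C=C(\C)CCCC(C)(C)O[Si](CC)(CC)CC)c2)cc(O[Si](C(C)C)(C(C)C)C(C)C)cc1O[Si](C(C)C)(C(C)C)C(C)C | intermediate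
15 | (2S)-2-{3-[(2E)-3,7-dimethyl-7-(triethylsilyloxy)oct-2-en-1-yl]-4,5-bis(triisopropylsilyloxy)phenyl}-4-(triethylsilyloxy)-5,7-bis(triisopropylsilyloxy)-2H-chromene | CC[Si](CC)(CC)OC1=C[C@@H](c2cc(O[Si](C(C)C)(C(C)C)C(C)C)c(O[Si](C(C)C)(C(C)C)C(C)C)c(C/C=C(\C)CCCC(C)(C)O[Si](CC)(CC)CC)c2)Oc2cc(O[Si](C(C)C)(C(C)C)C(C)C)cc(O[Si](C(C)C)(C(C)C)C(C)C)c12 | intermediate
16 | propolin B, (2S)-2-{3,4-dihydroxy-5-[(2E)-7-hydroxy-3,7-dimethyloct-2-en-1-yl]phenyl}-5,7-dihydroxy-2,3-dihydro-4H-chromen-4-one | C/C(=C\Cc1cc([C@@H]2CC(=O)c3c(O)cc(O)cc3O2)cc(O)c1O)CCCC(C)(C)O | target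

Total step count: 12.
Longest linear sequence: 10 steps (3 → 4 → 5 → 6 → 7 → 8 → 9 → 13 → 14 → 15 → 16; steps 2–7 and 9–12).

Steps most likely to fail

Step 9 (asymmetric allylic etherification). The chelated, weakly nucleophilic ortho-acetyl phenoxide may attack slowly or through carbon of the electron-rich ring. The product, an allylic ether of a good leaving group on an electron-rich arylallyl unit, may also re-ionize on iridium, eroding enantiopurity and leaking to the linear ether. The fallback sets the stereocentre by reagent-controlled epoxidation and sets out from alcohol 8. Sharpless asymmetric epoxidation (Ti(OiPr)4, L-(+)-diethyl tartrate, t-BuOOH, 4 Å sieves, CH2Cl2, −20 °C) should give the (2S,3S)-epoxy alcohol F1. Lithium phenoxide 12 (THF/DMF, 50 °C) should open it at the benzylic carbon with inversion, as phenoxides do with 3-arylglycidols, to give the (2S,3R)-3-aryl-3-aryloxypropane-1,2-diol F2. 1,1'-Thiocarbonyldiimidazole converts the diol into the cyclic thionocarbonate F3. Corey–Winter olefination with 1,3-dimethyl-2-phenyl-1,3,2-diazaphospholidine at 40 °C then gives the terminal alkene. The fallback comes back to the route at ether 13.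

Step 11 (ring-closing metathesis). The hindered 1,1-disubstituted enol ether on a 2,6-disubstituted arene may not be engaged by the ruthenium carbene. Dimerization through the vinyl group, isomerization of the allyl ether or hydrolysis of the silyl enol ether could then take over. The fallback closes the same C3–C4 bond by a titanium-alkylidene olefin–ester cyclization and sets out from carbonate 9. Commercial methyl 2,4,6-trihydroxybenzoate F4 is silylated (TIPSCl, imidazole) to methyl 2-hydroxy-4,6-bis(triisopropylsilyloxy)benzoate F5. F5, deprotonated with LiN(SiMe3)2, is coupled with 9 under the conditions of step 9 to give the (S)-allyl aryl ether ester F6. The tertiary alcohol is protected (TESOTf, 2,6-lutidine) to give the TES ether F7. Takai–Utimoto conditions (TiCl4, Zn, PbCl2 cat., TMEDA, CH3CHBr2, THF/CH2Cl2, rt to 65 °C) should convert ester and vinyl group into the silylated 4-methoxy-2H-chromene F8. Bu4NF/AcOH removes the silyl groups to give the free 4-methoxy-2H-chromene F9. Dilute aqueous HCl in THF hydrolyses the methyl enol ether, and the fallback comes back at target 16.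

Step 4 (allyl–aryl coupling). Slow transmetalation of the hindered arylboronate may allow protodeboronation, E/Z scrambling of the π-allyl intermediate, β-hydride elimination to a diene, or capture of the π-allyl by the tertiary hydroxyl. The fallback reverses the polarity of the partners so that no electrophilic π-allyl is formed from the side chain in the coupling; it sets out from bromide 4 and acetate 2. Horner–Wadsworth–Emmons olefination of 4 (triethyl phosphonoacetate, LiCl, DBU) gives ethyl (2E)-3-[3-bromo-4,5-bis(triisopropylsilyloxy)phenyl]prop-2-enoate F10. Palladium-catalysed borylation of 2 (B2pin2, Pd2(dba)3, DMSO, 50 °C) gives the (E)-allylboronate F11. Suzuki–Miyaura coupling of F10 with F11 (Pd(OAc)2 with a bulky dialkylbiarylphosphine such as t-BuXPhos, aqueous K3PO4, THF, 40 °C), run for linear selectivity, comes back to the route at ester 7.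

Further compounds
F1 | step 9 | [(2S,3S)-3-{3-[(2E)-7-hydroxy-3,7-dimethyloct-2-en-1-yl]-4,5-bis(triisopropylsilyloxy)phenyl}oxiran-2-yl]methanol | OC[C@@H]1O[C@H]1c2cc(O[Si](C(C)C)(C(C)C)C(C)C)c(O[Si](C(C)C)(C(C)C)C(C)C)c(C/C=C(\C)CCCC(C)(C)O)c2
F2 | step 9 | (2S,3R)-3-[2-acetyl-3,5-bis(triisopropylsilyloxy)phenoxy]-3-{3-[(2E)-7-hydroxy-3,7-dimethyloct-2-en-1-yl]-4,5-bis(triisopropylsilyloxy)phenyl}propane-1,2-diol | CC(=O)c1c(O[C@@H]([C@@H](O)CO)c2cc(O[Si](C(C)C)(C(C)C)C(C)C)c(O[Si](C(C)C)(C(C)C)C(C)C)c(C/C=C(\C)CCCC(C)(C)O)c2)cc(O[Si](C(C)C)(C(C)C)C(C)C)cc1O[Si](C(C)C)(C(C)C)C(C)C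
F3 | step 9 | cyclic thionocarbonate (1,3-dioxolane-2-thione) of diol F2 | CC(=O)c1c(O[C@@H]([C@@H]3COC(=S)O3)c2cc(O[Si](C(C)C)(C(C)C)C(C)C)c(O[Si](C(C)C)(C(C)C)C(C)C)c(C/C=C(\C)CCCC(C)(C)O)c2)cc(O[Si](C(C)C)(C(C)C)C(C)C)cc1O[Si](C(C)C)(C(C)C)C(C)C
F4 | step 11 | methyl 2,4,6-trihydroxybenzoate | COC(=O)c1c(O)cc(O)cc1O
F5 | step 11 | methyl 2-hydroxy-4,6-bis(triisopropylsilyloxy)benzoate | COC(=O)c1c(O)cc(O[Si](C(C)C)(C(C)C)C(C)C)cc1O[Si](C(C)C)(C(C)C)C(C)C
F6 | step 11 | methyl 2-({(1S)-1-[3-((2E)-7-hydroxy-3,7-dimethyloct-2-en-1-yl)-4,5-bis(triisopropylsilyloxy)phenyl]prop-2-en-1-yl}oxy)-4,6-bis(triisopropylsilyloxy)benzoate | COC(=O)c1c(O[C@@H](C=C)c2cc(O[Si](C(C)C)(C(C)C)C(C)C)c(O[Si](C(C)C)(C(C)C)C(C)C)c(C/C=C(\C)CCCC(C)(C)O)c2)cc(O[Si](C(C)C)(C(C)C)C(C)C)cc1O[Si](C(C)C)(C(C)C)C(C)C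
F7 | step 11 | tertiary triethylsilyl ether of F6 | COC(=O)c1c(O[C@@H](C=C)c2cc(O[Si](C(C)C)(C(C)C)C(C)C)c(O[Si](C(C)C)(C(C)C)C(C)C)c(C/C=C(\C)CCCC(C)(C)O[Si](CC)(CC)CC)c2)cc(O[Si](C(C)C)(C(C)C)C(C)C)cc1O[Si](C(C)C)(C(C)C)C(C)C
F8 | step 11 | (2S)-2-{3-[(2E)-3,7-dimethyl-7-(triethylsilyloxy)oct-2-en-1-yl]-4,5-bis(triisopropylsilyloxy)phenyl}-4-methoxy-5,7-bis(triisopropylsilyloxy)-2H-chromene | COC1=C[C@@H](c2cc(O[Si](C(C)C)(C(C)C)C(C)C)c(O[Si](C(C)C)(C(C)C)C(C)C)c(C/C=C(\C)CCCC(C)(C)O[Si](CC)(CC)CC)c2)Oc2cc(O[Si](C(C)C)(C(C)C)C(C)C)cc(O[Si](C(C)C)(C(C)C)C(C)C)c12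
F9 | step 11 | (2S)-2-{3,4-dihydroxy-5-[(2E)-7-hydroxy-3,7-dimethyloct-2-en-1-yl]phenyl}-4-methoxy-2H-chromene-5,7-diol | COC1=C[C@@H](c2cc(O)c(O)c(C/C=C(\C)CCCC(C)(C)O)c2)Oc2cc(O)cc(O)c12
F10 | step 4 | ethyl (2E)-3-[3-bromo-4,5-bis(triisopropylsilyloxy)phenyl]prop-2-enoate | CCOC(=O)/C=C/c1cc(O[Si](C(C)C)(C(C)C)C(C)C)c(O[Si](C(C)C)(C(C)C)C(C)C)c(Br)c1
F11 | step 4 | (6E)-2,6-dimethyl-8-(4,4,5,5-tetramethyl-1,3,2-dioxaborolan-2-yl)oct-6-en-2-ol | CC(C)(O)CCC/C(C)=C/CB1OC(C)(C)C(C)(C)O1
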